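**Retrosynthetic overview**
1. The C40 polyene is cut at C11=C12 and C11'=C12' (two Wittig unions): a C15 ε-end phosphonium salt, the C10 trienedial, and a C15 epoxy-dienal.
2. The ε-ring is made by closing the C5'–C6' bond of an open-chain, achiral iodo-dienone with a palladium-catalysed enantioselective γ-alkenylation, giving (R)-α-ionone.
3. Enabling feature: C6' of the ε-ring is a doubly allylic methine. It is the γ-carbon of the C9' carbonyl through C7'=C8' (a dienolate carbon) and is bonded to C5', the methyl-bearing alkenyl carbon of the ring C4'=C5' bond (a cis-alkenyl iodide carbon).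
4. The epoxy end comes from β-cyclocitral (six-membered ring purchased); the oxirane is closed by Sharpless asymmetric epoxidation of β-cyclogeraniol, which sets C5 and C6.
5. Ring order: ε-ring (step 5), then oxirane (step 12) in the second branch; the branches are joined in step 16.

Key step: step 5

Assumption: the sense of asymmetric induction in step 5 cannot be predicted with certainty, so DTBM-SEGPHOS stands for whichever ligand antipode delivers the (R)-product.

**Step 1**
Reactants: 1 methyl 3,3-dimethylpent-4-enoate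
Product: 2 methyl 3,3-dimethyl-6-oxohexanoate
Conditions: Rh(acac)(CO)2 (0.5 mol %), Xantphos (1 mol %), CO/H2 (1:1, 10 bar), toluene, 80 °C
Reagents that add atoms: carbon monoxide, [C-]#[O+]
Why: Rhodium-catalysed hydroformylation of a monosubstituted alkene should give only the linear aldehyde, because the adjacent quaternary carbon and the wide-bite-angle ligand block branched insertion, and the ester is inert.

**Step 2**
Reactants: 2 methyl 3,3-dimethyl-6-oxohexanoate
Product: 3 methyl (6Z)-7-iodo-3,3-dimethyloct-6-enoate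
Conditions: EtPPh3I, n-BuLi, THF, 0 °C; I2, −78 °C; NaN(SiMe3)2, −78 to −20 °C; then 2, −78 °C to rt
Reagents that add atoms: ethyltriphenylphosphonium iodide, CC[P+](c1ccccc1)(c1ccccc1)c1ccccc1.[I-]; iodine, II
Why: Stork–Zhao-type α-iodo Wittig olefination, in which the (1-iodoethylidene)phosphorane made in the flask attacks the aldehyde much faster than the ester and should give the (Z)-2-iodoalk-2-ene (iodine cis to the chain) under kinetic control.

**Step 3**
Reactants: 3 methyl (6Z)-7-iodo-3,3-dimethyloct-6-enoate
Product: 5 (6Z)-7-iodo-3,3-dimethyloct-6-enal, via diisobutylaluminium hemiacetalate 4 (not isolated)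
Conditions: i-Bu2AlH (1.1 equiv), CH2Cl2, −78 °C; then aqueous Rochelle salt
Reagents that add atoms: none
Why: Partial reduction of an ester, in which the tetrahedral aluminium hemiacetalate is stable at −78 °C and releases the aldehyde only on hydrolysis, while the alkenyl iodide is untouched.

**Step 4**
Reactants: 5 (6Z)-7-iodo-3,3-dimethyloct-6-enal
Product: 6 (3E,9Z)-10-iodo-6,6-dimethylundeca-3,9-dien-2-one
Conditions: Ph3P=CHCOCH3 (1.3 equiv), toluene, 80 °C
Reagents that add atoms: 1-(triphenylphosphoranylidene)propan-2-one, CC(=O)C=P(c1ccccc1)(c1ccccc1)c1ccccc1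
Why: Wittig reaction of a stabilised ylide with an unhindered aldehyde should give the (E)-enone and leave the alkenyl iodide intact.

**Step 5**
Reactants: 6 (3E,9Z)-10-iodo-6,6-dimethylundeca-3,9-dien-2-one
Product: 7 (R)-α-ionone [(3E)-4-[(1R)-2,6,6-trimethylcyclohex-2-en-1-yl]but-3-en-2-one]
Conditions: Pd2(dba)3 (2.5 mol %), DTBM-SEGPHOS (6 mol %, antipode giving the (R)-ketone), K3PO4 (2 equiv), toluene (0.02 M), 60 °C, argon
Reagents that add atoms: none
Why: Proposed new method: zerovalent palladium inserts into the C10–I bond with retention of the Z geometry, K3PO4 converts the enone reversibly into its extended dienolate, and C–C reductive elimination from the divalent palladium alkenyl dienolate joins the γ-carbon C5 to C10; the closest known reactions are the palladium-catalysed intramolecular α-alkenylation of ketone enolates with alkenyl halides, the intermolecular γ-arylation of enone dienolates and the asymmetric α-vinylation of ketones with chiral phosphines, but an enantioselective intramolecular γ-alkenylation that creates a tertiary doubly allylic centre has not been shown. The six-membered ring closes by exo attack of the dienolate γ-carbon on the alkenyl carbon (reductive elimination from a seven-membered palladacycle), so the C9=C10 bond ends endocyclic and the enone stays exocyclic. The one new stereocentre (ring C1, R) is set in the bond-forming event by the chiral bisphosphine, which selects between the two enantiofacial allyl-type dienolate complexes; these should interconvert through the O-bound dienolate faster than they eliminate. Regioselectivity is secured by ring size, since α- or α'-coupling would need an eight- or ten-membered ring, and only the Z-iodide can cyclise. The E-enone geometry is kept because the dienolate is formed from the E-enone in its s-trans form. The weak, insoluble base and moderate temperature are chosen so that the hindered doubly allylic C–H of the product is not deprotonated again (no racemisation, no shift to the β-isomer), and high dilution suppresses intermolecular coupling and the slower 7-exo Heck insertion.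

**Step 6**
Reactants: 7 (R)-α-ionone
Product: 8 (1E)-3-methyl-1-[(1R)-2,6,6-trimethylcyclohex-2-en-1-yl]penta-1,4-dien-3-ol (both C3 epimers)
Conditions: CH2=CHMgBr (1.3 equiv), THF, −20 to 0 °C; then aqueous NH4Cl
Reagents that add atoms: vinylmagnesium bromide, C=C[Mg]Br
Why: Grignard 1,2-addition to the enone should dominate for this hard nucleophile at low temperature; the new carbinol centre forms as an epimer mixture that is erased in step 7, and the ring stereocentre is not touched.

**Step 7**
Reactants: 8 (1E)-3-methyl-1-[(1R)-2,6,6-trimethylcyclohex-2-en-1-yl]penta-1,4-dien-3-ol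
Product: 9 [(2E,4E)-3-methyl-5-[(1R)-2,6,6-trimethylcyclohex-2-en-1-yl]penta-2,4-dien-1-yl]triphenylphosphonium bromide
Conditions: PPh3·HBr (1.05 equiv), MeOH/CH2Cl2, 0 °C to rt; crystallisation
Reagents that add atoms: triphenylphosphine hydrobromide, [Br-].[PH+](c1ccccc1)(c1ccccc1)c1ccccc1
Why: Allylic transposition (SN1'), in which the tertiary bis-allylic alcohol ionises to a pentadienyl cation that PPh3 captures at the primary terminus to give the conjugated (E)-phosphonium salt, the standard way to ionone-derived Wittig salts.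

**Step 8**
Reactants: 9 C15 phosphonium bromide; 10 (2E,4E,6E)-2,7-dimethylocta-2,4,6-trienedial (2.5 equiv)
Product: 12 (2E,4E,6E,8E,10E,12E)-2,7,11-trimethyl-13-[(1R)-2,6,6-trimethylcyclohex-2-en-1-yl]trideca-2,4,6,8,10,12-hexaenal, via the 8Z isomer 11 (not isolated)
Conditions: NaOMe, MeOH/CH2Cl2, 0 °C to rt, dark; then I2 (cat.), hexane/CH2Cl2, daylight, rt
Reagents that add atoms: none
Why: Wittig mono-olefination of the symmetrical dialdehyde (kept in excess) by the semi-stabilised ylide should give an E/Z mixture at the new disubstituted double bond, and iodine-catalysed equilibration funnels the hindered Z isomer into the all-E aldehyde.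

**Step 9**
Reactants: 12 C25 hexaenal
Product: 13 (2E,4E,6E,8E,10E,12E)-2,7,11-trimethyl-13-[(1R)-2,6,6-trimethylcyclohex-2-en-1-yl]trideca-2,4,6,8,10,12-hexaen-1-ol
Conditions: NaBH4, MeOH/THF, 0 °C
Reagents that add atoms: none
Why: Borohydride 1,2-reduction of a polyenal should give the primary allylic alcohol without touching the polyene.

**Step 10**
Reactants: 13 C25 hexaenol
Product: 14 [(2E,4E,6E,8E,10E,12E)-2,7,11-trimethyl-13-[(1R)-2,6,6-trimethylcyclohex-2-en-1-yl]trideca-2,4,6,8,10,12-hexaen-1-yl]triphenylphosphonium bromide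
Conditions: PPh3·HBr (1.05 equiv), MeOH/CH2Cl2, 0 °C to rt, dark
Reagents that add atoms: triphenylphosphine hydrobromide, [Br-].[PH+](c1ccccc1)(c1ccccc1)c1ccccc1
Why: Phosphonium salt formation from a polyenyl primary allylic alcohol through the delocalised cation, captured by PPh3 at the terminal carbon as in the conversion of retinol into its Wittig salt.

**Step 11**
Reactants: 15 β-cyclocitral (2,6,6-trimethylcyclohex-1-ene-1-carbaldehyde)
Product: 16 β-cyclogeraniol [(2,6,6-trimethylcyclohex-1-en-1-yl)methanol]
Conditions: NaBH4, MeOH, 0 °C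
Reagents that add atoms: none
Why: Borohydride 1,2-reduction of the hindered enal should give the allylic alcohol needed for directed epoxidation.

**Step 12**
Reactants: 16 β-cyclogeraniol
Product: 17 [(1R,6R)-2,2,6-trimethyl-7-oxabicyclo[4.1.0]heptan-1-yl]methanol
Conditions: Ti(OiPr)4 (10 mol %), D-(−)-diethyl tartrate (12 mol %), t-BuOOH (2 equiv, in isooctane), 4 Å molecular sieves, CH2Cl2, −20 °C
Reagents that add atoms: tert-butyl hydroperoxide, CC(C)(C)OO
Why: Sharpless asymmetric epoxidation, in which the titanium tartrate delivers oxygen to one face of the allylic alcohol and so sets both oxirane carbons at once (cis by necessity); the unnatural D-(−)-tartrate is chosen because the natural tartrate gives the (2S,3S)-type antipode.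

**Step 13**
Reactants: 17 epoxy alcohol
Product: 18 (1S,6R)-2,2,6-trimethyl-7-oxabicyclo[4.1.0]heptane-1-carbaldehyde
Conditions: Dess–Martin periodinane, pyridine, CH2Cl2, 0 °C to rt
Reagents that add atoms: none
Why: Dess–Martin oxidation under buffered conditions should give the epoxy aldehyde, which cannot epimerise because its α-carbon is quaternary (the change of descriptor at C1 is only a priority change).

**Step 14**
Reactants: 18 epoxy aldehyde
Product: 19 (2E,4E)-3-methyl-5-[(1S,6R)-2,2,6-trimethyl-7-oxabicyclo[4.1.0]heptan-1-yl]penta-2,4-dienenitrile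
Conditions: diethyl (3-cyano-2-methylallyl)phosphonate (1.3 equiv), KOtBu, THF, −30 to 0 °C; chromatography
Reagents that add atoms: diethyl (3-cyano-2-methylprop-2-en-1-yl)phosphonate (E/Z mixture), CCOP(=O)(CC(C)=CC#N)OCC
Why: Horner–Wadsworth–Emmons olefination with the C5 phosphonate should form the new double bond E and, through the equilibrating allylic anion, mainly the 2E nitrile, with any 2Z isomer removed by chromatography.

**Step 15**
Reactants: 19 C15 epoxy nitrile
Product: 21 (2E,4E)-3-methyl-5-[(1S,6R)-2,2,6-trimethyl-7-oxabicyclo[4.1.0]heptan-1-yl]penta-2,4-dienal, via N-diisobutylaluminio aldimine 20 (not isolated)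
Conditions: i-Bu2AlH (1.2 equiv), toluene, −78 °C; then wet silica gel, 0 °C
Reagents that add atoms: water, O
Why: Partial reduction of the nitrile stops at the aluminium aldiminate, which nearly neutral hydrolysis converts into the dienal without opening the acid-sensitive vinylogous epoxide.

**Step 16**
Reactants: 14 C25 phosphonium bromide; 21 C15 epoxy dienal
Product: 23 (all-E)-(5R,6S,6'R)-5,6-epoxy-5,6-dihydro-β,ε-carotene, via the 11Z isomer 22 (not isolated)
Conditions: NaOMe, MeOH/CH2Cl2, 0 °C to rt, dark, argon; then heptane, reflux; crystallisation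
Reagents that add atoms: none
Why: Wittig union of the polyenyl ylide with the epoxy dienal forms C11=C12 as an E/Z mixture, and heating without acid or iodine should convert the hindered 11Z isomer into the all-E target while the epoxide and all three stereocentres stay untouched.

**Compound list**
1 | methyl 3,3-dimethylpent-4-enoate | COC(=O)CC(C)(C)C=C | starting material
2 | methyl 3,3-dimethyl-6-oxohexanoate | COC(=O)CC(C)(C)CCC=O | intermediate
3 | methyl (6Z)-7-iodo-3,3-dimethyloct-6-enoate | COC(=O)CC(C)(C)CC/C=C(I)/C | intermediate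
4 | diisobutylaluminium hemiacetalate, {[(6Z)-7-iodo-1-methoxy-3,3-dimethyloct-6-en-1-yl]oxy}bis(2-methylpropyl)alane | COC(CC(C)(C)CC/C=C(I)/C)O[Al](CC(C)C)CC(C)C | intermediate
5 | (6Z)-7-iodo-3,3-dimethyloct-6-enal | O=CCC(C)(C)CC/C=C(I)/C | intermediate
6 | (3E,9Z)-10-iodo-6,6-dimethylundeca-3,9-dien-2-one | CC(=O)/C=C/CC(C)(C)CC/C=C(I)/C | intermediate
7 | (R)-α-ionone, (3E)-4-[(1R)-2,6,6-trimethylcyclohex-2-en-1-yl]but-3-en-2-one | CC1=CCCC(C)(C)[C@H]1/C=C/C(C)=O | intermediate
8 | (1E)-3-methyl-1-[(1R)-2,6,6-trimethylcyclohex-2-en-1-yl]penta-1,4-dien-3-ol (both C3 epimers) | CC1=CCCC(C)(C)[C@H]1/C=C/C(C)(O)C=C | intermediate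
9 | [(2E,4E)-3-methyl-5-[(1R)-2,6,6-trimethylcyclohex-2-en-1-yl]penta-2,4-dien-1-yl]triphenylphosphonium bromide | CC1=CCCC(C)(C)[C@H]1/C=C/C(C)=C/C[P+](c1ccccc1)(c1ccccc1)c1ccccc1.[Br-] | intermediate
10 | (2E,4E,6E)-2,7-dimethylocta-2,4,6-trienedial | O=C/C(C)=C/C=C/C=C(C)/C=O | starting material
11 | (2E,4E,6E,8Z,10E,12E)-2,7,11-trimethyl-13-[(1R)-2,6,6-trimethylcyclohex-2-en-1-yl]trideca-2,4,6,8,10,12-hexaenal | CC1=CCCC(C)(C)[C@H]1/C=C/C(C)=C/C=C\C(C)=C\C=C\C=C(C)\C=O | intermediate
12 | (2E,4E,6E,8E,10E,12E)-2,7,11-trimethyl-13-[(1R)-2,6,6-trimethylcyclohex-2-en-1-yl]trideca-2,4,6,8,10,12-hexaenal | CC1=CCCC(C)(C)[C@H]1/C=C/C(C)=C/C=C/C(C)=C/C=C/C=C(C)/C=O | intermediate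
13 | (2E,4E,6E,8E,10E,12E)-2,7,11-trimethyl-13-[(1R)-2,6,6-trimethylcyclohex-2-en-1-yl]trideca-2,4,6,8,10,12-hexaen-1-ol | CC1=CCCC(C)(C)[C@H]1/C=C/C(C)=C/C=C/C(C)=C/C=C/C=C(C)/CO | intermediate
14 | [(2E,4E,6E,8E,10E,12E)-2,7,11-trimethyl-13-[(1R)-2,6,6-trimethylcyclohex-2-en-1-yl]trideca-2,4,6,8,10,12-hexaen-1-yl]triphenylphosphonium bromide | CC1=CCCC(C)(C)[C@H]1/C=C/C(C)=C/C=C/C(C)=C/C=C/C=C(C)/C[P+](c1ccccc1)(c1ccccc1)c1ccccc1.[Br-] | intermediate
15 | β-cyclocitral, 2,6,6-trimethylcyclohex-1-ene-1-carbaldehyde | CC1=C(C=O)C(C)(C)CCC1 | starting material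
16 | β-cyclogeraniol, (2,6,6-trimethylcyclohex-1-en-1-yl)methanol | CC1=C(CO)C(C)(C)CCC1 | intermediate
17 | [(1R,6R)-2,2,6-trimethyl-7-oxabicyclo[4.1.0]heptan-1-yl]methanol | OC[C@@]12O[C@]1(C)CCCC2(C)C | intermediate
18 | (1S,6R)-2,2,6-trimethyl-7-oxabicyclo[4.1.0]heptane-1-carbaldehyde | O=C[C@@]12O[C@]1(C)CCCC2(C)C | intermediate
19 | (2E,4E)-3-methyl-5-[(1S,6R)-2,2,6-trimethyl-7-oxabicyclo[4.1.0]heptan-1-yl]penta-2,4-dienenitrile | N#C/C=C(C)/C=C/[C@@]12O[C@]1(C)CCCC2(C)C | intermediate
20 | N-diisobutylaluminio aldimine of 21 | CC(C)C[Al](CC(C)C)N=C/C=C(C)/C=C/[C@@]12O[C@]1(C)CCCC2(C)C | intermediate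
21 | (2E,4E)-3-methyl-5-[(1S,6R)-2,2,6-trimethyl-7-oxabicyclo[4.1.0]heptan-1-yl]penta-2,4-dienal | O=C/C=C(C)/C=C/[C@@]12O[C@]1(C)CCCC2(C)C | intermediate
22 | (11Z)-(5R,6S,6'R)-5,6-epoxy-5,6-dihydro-β,ε-carotene | CC1=CCCC(C)(C)[C@H]1/C=C/C(C)=C/C=C/C(C)=C/C=C/C=C(C)/C=C\C=C(C)\C=C\[C@@]12O[C@]1(C)CCCC2(C)C | intermediate
23 | (all-E)-(5R,6S,6'R)-5,6-epoxy-5,6-dihydro-β,ε-carotene | CC1=CCCC(C)(C)[C@H]1/C=C/C(C)=C/C=C/C(C)=C/C=C/C=C(C)/C=C/C=C(C)/C=C/[C@@]12O[C@]1(C)CCCC2(C)C | target

**Totals**
Total step count: 16. Longest linear sequence: 11 steps (steps 1 to 10, then step 16); the epoxy branch is steps 11 to 15.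

**Steps most likely to fail**

Step 5 (proposed new method). The chiral ligand may not discriminate the two faces of the dienolate well enough. The product may also lose enantiopurity by renewed γ-deprotonation with drift towards the conjugated β-isomer, or Heck insertion into the enone may compete. The fallback uses known chemistry, sets out from 3 and comes back at 7. Ester 3 is cyclised by the known palladium-catalysed intramolecular α-alkenylation of an ester enolate (Pd2(dba)3, t-Bu3P, LiN(SiMe3)2, toluene, rt), which closes the same bond with no demand for asymmetric induction and should give racemic methyl 2,6,6-trimethylcyclohex-2-ene-1-carboxylate F1. Saponification (KOH, aqueous ethylene glycol, 120 °C) gives racemic 2,6,6-trimethylcyclohex-2-ene-1-carboxylic acid F2. Classical resolution by fractional crystallisation with 1-phenylethylamine (whichever antipode gives the less soluble salt of the (R)-acid) gives 1-phenylethylammonium (1R)-2,6,6-trimethylcyclohex-2-ene-1-carboxylate F3, and dilute HCl releases (1R)-2,6,6-trimethylcyclohex-2-ene-1-carboxylic acid F4. LiAlH4 in Et2O gives [(1R)-2,6,6-trimethylcyclohex-2-en-1-yl]methanol F5. Buffered Dess–Martin oxidation gives (1R)-2,6,6-trimethylcyclohex-2-ene-1-carbaldehyde F6, which is used at once in a Wittig reaction with 1-(triphenylphosphoranylidene)propan-2-one (CH2Cl2, rt) to give 7.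

Step 16. The ylide may give poor E/Z control at C11=C12 with incomplete thermal convergence, and the vinylogous epoxide may rearrange to the 5,8-furanoid oxide during the basic olefination or the heating. The fallback keeps the epoxide on the electrophile and changes the nucleophile to an E-selective phosphonate carbanion; it sets out from 13 and comes back at 23. Alcohol 13 is converted (PBr3, pyridine, Et2O, −20 °C) into (2E,4E,6E,8E,10E,12E)-1-bromo-2,7,11-trimethyl-13-[(1R)-2,6,6-trimethylcyclohex-2-en-1-yl]trideca-2,4,6,8,10,12-hexaene F7, used crude. Michaelis–Becker reaction with NaP(O)(OEt)2 (THF, 0 °C) gives diethyl [(2E,4E,6E,8E,10E,12E)-2,7,11-trimethyl-13-[(1R)-2,6,6-trimethylcyclohex-2-en-1-yl]trideca-2,4,6,8,10,12-hexaen-1-yl]phosphonate F8. Horner–Wadsworth–Emmons reaction of F8 with 21 (KOtBu, THF, −30 °C) should give 23 directly, without a thermal isomerisation.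

Step 12. Enantiofacial control may be insufficient or turnover slow with the hindered tetrasubstituted alkene, and titanium species may open the epoxy alcohol. The fallback replaces asymmetric catalysis by resolution; it sets out from 16 and comes back at 17. Hydroxyl-directed epoxidation (VO(acac)2 cat., t-BuOOH, toluene, 0 °C) gives racemic (2,2,6-trimethyl-7-oxabicyclo[4.1.0]heptan-1-yl)methanol F9. Steglich esterification with (R)-2-methoxy-2-phenylacetic acid (DCC, DMAP, CH2Cl2) and chromatographic separation of the two diastereomeric esters gives [(1R,6R)-2,2,6-trimethyl-7-oxabicyclo[4.1.0]heptan-1-yl]methyl (2R)-2-methoxy-2-phenylacetate F10. Methanolysis (K2CO3, MeOH, 0 °C) gives 17.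

**Further compounds**
F1 | step 5 | methyl 2,6,6-trimethylcyclohex-2-ene-1-carboxylate (racemic) | COC(=O)C1C(C)=CCCC1(C)C
F2 | step 5 | 2,6,6-trimethylcyclohex-2-ene-1-carboxylic acid (racemic) | OC(=O)C1C(C)=CCCC1(C)C
F3 | step 5 | 1-phenylethylammonium (1R)-2,6,6-trimethylcyclohex-2-ene-1-carboxylate (one amine enantiomer, drawn without its configuration) | CC1=CCCC(C)(C)[C@H]1C(=O)[O-].CC([NH3+])c1ccccc1
F4 | step 5 | (1R)-2,6,6-trimethylcyclohex-2-ene-1-carboxylic acid | CC1=CCCC(C)(C)[C@H]1C(=O)O
F5 | step 5 | [(1R)-2,6,6-trimethylcyclohex-2-en-1-yl]methanol | CC1=CCCC(C)(C)[C@H]1CO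
F6 | step 5 | (1R)-2,6,6-trimethylcyclohex-2-ene-1-carbaldehyde | CC1=CCCC(C)(C)[C@H]1C=O
F7 | step 16 | (2E,4E,6E,8E,10E,12E)-1-bromo-2,7,11-trimethyl-13-[(1R)-2,6,6-trimethylcyclohex-2-en-1-yl]trideca-2,4,6,8,10,12-hexaene | CC1=CCCC(C)(C)[C@H]1/C=C/C(C)=C/C=C/C(C)=C/C=C/C=C(C)/CBr
F8 | step 16 | diethyl [(2E,4E,6E,8E,10E,12E)-2,7,11-trimethyl-13-[(1R)-2,6,6-trimethylcyclohex-2-en-1-yl]trideca-2,4,6,8,10,12-hexaen-1-yl]phosphonate | CC1=CCCC(C)(C)[C@H]1/C=C/C(C)=C/C=C/C(C)=C/C=C/C=C(C)/CP(=O)(OCC)OCC
F9 | step 12 | (2,2,6-trimethyl-7-oxabicyclo[4.1.0]heptan-1-yl)methanol (racemic) | OCC12OC1(C)CCCC2(C)C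
F10 | step 12 | [(1R,6R)-2,2,6-trimethyl-7-oxabicyclo[4.1.0]heptan-1-yl]methyl (2R)-2-methoxy-2-phenylacetate | CO[C@H](c1ccccc1)C(=O)OC[C@@]12O[C@]1(C)CCCC2(C)C
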